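**Retrosynthetic overview** (labdane-type numbering: ring A = C1–C5, C10; ring B = C5–C10; C17 = exocyclic CH2 on C8; C11–C15 = acid chain on C9)
1. End game: acid from ester hydrolysis after Horner–Wadsworth–Emmons reaction on the C13 methyl ketone; C8=CH2 by methylenation and 7α-OH by enolate hydroxylation of an 8-oxo-decalin.
2. Ring B (formed second): 6-endo acyl radical closure of C8 onto the terminal carbon (C7) of the vinyl group on C5.
3. Ring A and the ring-fusion bond (formed first): one-flask [2,3]-Wittig / anionic oxy-Cope / intramolecular Wittig sequence on a bis-allyl ether phosphonium salt. The enabling feature is that the C5–C10 bond is flanked by the two-carbon arms C1–C2 (ring A) and C6–C7 (ring B). A temporary C2–C7 bond therefore makes C5–C10 the new sigma bond of a 1,5-dien-3-olate, and C2 emerges as the aldehyde that closes six-membered ring A onto C3.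
4. Fragments: quaternary C4 from geraniol (asymmetric epoxidation, epoxy silyl ether rearrangement) and a reagent-controlled C5 carbinol; the (Z)-allyl chloride (C1, C2, C8–C13) from an organocatalytic Michael addition and cuprate/ynoate syn-addition; union by Williamson etherification.

Key step: step 15

Assumption: 3-(tert-butyldiphenylsilyloxy)propanal (6) is taken as a purchasable aldehyde; the route is otherwise from geraniol and methyl vinyl ketone.

**Step 1**
Reactants: 1 geraniol
Product: 2 (2S,3S)-2,3-epoxygeraniol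
Conditions: Ti(OiPr)4 (cat.), L-(+)-diethyl tartrate, t-BuOOH, 4 Å MS, CH2Cl2, −20 °C
Reagents that add atoms: tert-butyl hydroperoxide CC(C)(C)OO
Why: Sharpless asymmetric epoxidation touches only the allylic alkene, and the L-(+)-tartrate ligand sets the (2S,3S)-epoxide.

**Step 2**
Reactants: 2 (2S,3S)-2,3-epoxygeraniol
Product: 3 (2S,3S)-2,3-epoxygeranyl tert-butyldimethylsilyl ether
Conditions: t-BuMe2SiCl, imidazole, DMF, 23 °C
Reagents that add atoms: tert-butyldimethylsilyl chloride CC(C)(C)[Si](C)(C)Cl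
Why: Standard silylation of the primary alcohol supplies the siloxymethyl group needed for the next rearrangement.

**Step 3**
Reactants: 3 (2S,3S)-2,3-epoxygeranyl tert-butyldimethylsilyl ether
Product: 4 (S)-2-[(tert-butyldimethylsilyloxy)methyl]-2,6-dimethylhept-5-enal
Conditions: MeAl(OAr)2 (Ar = 4-bromo-2,6-di-tert-butylphenyl), CH2Cl2, −78 °C
Reagents that add atoms: none
Why: Lewis-acid-promoted epoxy silyl ether rearrangement: the tertiary C–O bond ionises and the siloxymethyl group migrates anti with inversion, so the epoxide chirality becomes the quaternary centre (future C4).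

**Step 4**
Reactants: 4 (S)-2-[(tert-butyldimethylsilyloxy)methyl]-2,6-dimethylhept-5-enal
Product: 5 (3R,4S)-4-[(tert-butyldimethylsilyloxy)methyl]-4,8-dimethylnona-1,7-dien-3-ol
Conditions: Zn(CH=CH2)2, (+)-3-exo-(dimethylamino)isoborneol (10 mol %), toluene/Et2O, 0 °C
Reagents that add atoms: divinylzinc C=C[Zn]C=C
Why: Amino-alcohol-catalysed vinylzinc addition sets the (R)-carbinol (future C5) by reagent control, which is needed because the quaternary neighbour cannot tell methyl from the homoprenyl chain.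

**Step 5**
Reactants: 6 3-(tert-butyldiphenylsilyloxy)propanal; 7 methyl vinyl ketone
Product: 8 (S)-2-[(tert-butyldiphenylsilyloxy)methyl]-5-oxohexanal
Conditions: (S)-α,α-diphenylprolinol trimethylsilyl ether (10 mol %), ethyl 3,4-dihydroxybenzoate (20 mol %), neat, 4 °C
Reagents that add atoms: none
Why: Enamine-catalysed asymmetric Michael addition of an aldehyde to an enone; the shielded enamine face sets the (S)-centre (future C9) and brings in the C11–C13 ketone chain.

**Step 6**
Reactants: 8 (S)-2-[(tert-butyldiphenylsilyloxy)methyl]-5-oxohexanal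
Product: 9 (R)-7,7-dibromo-5-[(tert-butyldiphenylsilyloxy)methyl]hept-6-en-2-one
Conditions: CBr4, PPh3, CH2Cl2, 0 °C
Reagents that add atoms: carbon tetrabromide BrC(Br)(Br)Br
Why: Corey–Fuchs dibromo-olefination is selective for the aldehyde over the methyl ketone and does not touch the stereocentre.

**Step 7**
Reactants: 9 (R)-7,7-dibromo-5-[(tert-butyldiphenylsilyloxy)methyl]hept-6-en-2-one
Product: 10 1,3-dioxolane ketal of 9
Conditions: ethylene glycol, pyridinium p-toluenesulfonate, benzene, reflux (Dean–Stark)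
Reagents that add atoms: ethylene glycol OCCO
Why: Ketalisation masks the methyl ketone against the organolithium, cuprate and base steps that follow.

**Step 8**
Reactants: 10 1,3-dioxolane ketal of 9
Product: 12 methyl (R)-4-[(tert-butyldiphenylsilyloxy)methyl]-6-(2-methyl-1,3-dioxolan-2-yl)hex-2-ynoate, via lithium acetylide 11 (not isolated)
Conditions: n-BuLi (2.2 equiv), THF, −78 → 0 °C; ClCO2Me, −78 °C
Reagents that add atoms: methyl chloroformate COC(=O)Cl
Why: Second half of the Corey–Fuchs sequence (bromine–lithium exchange, 1,2-shift, deprotonation), with the alkynyllithium trapped as the ynoate.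

**Step 9**
Reactants: 12 methyl (R)-4-[(tert-butyldiphenylsilyloxy)methyl]-6-(2-methyl-1,3-dioxolan-2-yl)hex-2-ynoate
Product: 13 methyl (2Z,4R)-4-[(tert-butyldiphenylsilyloxy)methyl]-3-methyl-6-(2-methyl-1,3-dioxolan-2-yl)hex-2-enoate
Conditions: LiCuMe2 (from MeLi and CuI), THF, −78 °C; MeOH, −78 °C
Reagents that add atoms: lithium dimethylcuprate C[Cu-]C.[Li+]
Why: Syn-carbocupration of the ynoate with protonation at −78 °C puts the new methyl cis to hydrogen, so the C9 branch ends up cis to the ester (the Z geometry the key step needs).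

**Step 10**
Reactants: 13 methyl (2Z,4R)-4-[(tert-butyldiphenylsilyloxy)methyl]-3-methyl-6-(2-methyl-1,3-dioxolan-2-yl)hex-2-enoate
Product: 14 (2Z,4R)-4-[(tert-butyldiphenylsilyloxy)methyl]-3-methyl-6-(2-methyl-1,3-dioxolan-2-yl)hex-2-en-1-ol
Conditions: i-Bu2AlH, CH2Cl2, −78 °C
Reagents that add atoms: none
Why: 1,2-Reduction of the enoate to the neryl-type allylic alcohol with the alkene geometry retained.

**Step 11**
Reactants: 14 (2Z,4R)-allylic alcohol
Product: 16 (2Z,4R)-allyl chloride of 14, via mesylate 15 (not isolated)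
Conditions: MeSO2Cl, 2,4,6-collidine, LiCl, DMF, 0 °C
Reagents that add atoms: lithium chloride [Li+].[Cl-]
Why: Mesylation followed by SN2 chloride displacement gives the primary allylic chloride without allylic transposition or Z/E isomerisation.

**Step 12**
Reactants: 5 (3R,4S)-vinyl carbinol; 16 (2Z,4R)-allyl chloride
Product: 17 bis-allyl ether (oxygen links C5 of 5 to C2 of 16)
Conditions: KH, THF, 0 °C; then 16, Bu4NI (cat.), 23 °C
Reagents that add atoms: none
Why: Williamson etherification at the unhindered primary allylic carbon joins the two fragments and keeps both stereocentres and the Z-alkene.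

**Step 13**
Reactants: 17 bis-allyl ether
Product: 18 primary alcohol of 17 (C3–OH)
Conditions: HF·pyridine, pyridine, THF, 0 → 23 °C
Reagents that add atoms: none
Why: Buffered HF removes the primary tert-butyldimethylsilyl ether and leaves the tert-butyldiphenylsilyl ether and the ketal.

**Step 14**
Reactants: 18 primary alcohol
Product: 20 C3 triphenylphosphonium triflate, via triflate 19 (not isolated)
Conditions: (CF3SO2)2O, 2,6-lutidine, CH2Cl2, −78 °C; then PPh3, −78 → 40 °C
Reagents that add atoms: triflic anhydride O=S(=O)(OS(=O)(=O)C(F)(F)F)C(F)(F)F; triphenylphosphine c1ccc(cc1)P(c1ccccc1)c1ccccc1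
Why: The neopentyl-type carbon needs the triflate leaving group for SN2 alkylation of the phosphine, and excess PPh3 in a non-ionising solvent suppresses rearrangement.

**Step 15**
Reactants: 20 C3 triphenylphosphonium triflate
Product: 23 ring A cyclohexene (C2=C3; vinyl on C5; quaternary C10), via lithium alkoxide ylide 21 (not isolated), via aldehyde ylide 22 (not isolated)
Conditions: KN(SiMe3)2 (1.0 equiv), THF, −78 °C; n-BuLi (1.1 equiv), −78 → −30 °C; 18-crown-6, −30 → 50 °C; AcOH (1.0 equiv), 0 → 50 °C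
Reagents that add atoms: none
Why: Proposed new method: KN(SiMe3)2 turns the phosphonium into a bystander ylide and n-BuLi lithiates the allylic O–CH2 group (C2); a [2,3]-Wittig shift through an envelope (quaternary C4 group pseudo-equatorial, alkenyl group exo) then builds the temporary C2–C7 bond, the (E)-C5=C6 alkene and alkoxide 21, relaying the C5–O configuration to C2. With K+/18-crown-6 the 1,5-dien-3-olate should undergo anionic oxy-Cope rearrangement through a chair (oxido group and C4 equatorial, the C9 branch of the (Z)-alkene axial, which also disfavours the oxido-axial chair), breaking C2–C7 and forming C5–C10 with the quaternary C10 and the C5 stereocentre in the anti (trans-decalin) relationship and absolute sense of the target. One equivalent of AcOH converts the enolate/ylide pair into aldehyde ylide 22, whose intramolecular Wittig reaction forms C2=C3 and closes six-membered ring A (ylide carbon C3 onto the C2 aldehyde, cis alkene by ring size). The closest known chemistry is the tandem [2,3]-Wittig/anionic oxy-Cope rearrangement of bis-allyl ethers and the intramolecular Wittig cyclisation of ω-oxoalkylphosphonium salts; new is running them in one flask with the ylide as bystander. The step needs metalation at C2–H2 rather than at the tertiary C5–H (shielded by quaternary C4), retention of both alkene geometries (low-temperature lithiation, fast shift) and a single aldehyde for the ylide (C7 ends as a vinyl CH2).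

**Step 16**
Reactants: 23 ring A cyclohexene
Product: 24 primary alcohol (C8–OH)
Conditions: Bu4NF, THF, 23 °C
Reagents that add atoms: none
Why: Fluoride cleaves the only remaining silyl ether.

**Step 17**
Reactants: 24 primary alcohol
Product: 25 C8 aldehyde
Conditions: Dess–Martin periodinane, NaHCO3, CH2Cl2, 0 → 23 °C
Reagents that add atoms: none
Why: Buffered, non-basic oxidation gives the α-branched aldehyde without affecting the three alkenes or the ketal.

**Step 18**
Reactants: 25 C8 aldehyde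
Product: 26 8-oxo-octalin (ring B closed, C2=C3 still present)
Conditions: t-C12H25SH (30 mol %), 1,1′-azobis(cyclohexanecarbonitrile), PhCl, 100 °C
Reagents that add atoms: none
Why: Thiol-catalysed acyl radical cyclisation: the C8 acyl radical should add 6-endo to the unhindered terminal carbon C7 (attack at C6 is blocked by the C5 neighbours), closing ring B as the trans-fused ketone because C5 and C10 are already fixed.

**Step 19**
Reactants: 26 8-oxo-octalin
Product: 27 8-oxo-decalin
Conditions: KO2CN=NCO2K, AcOH, pyridine/MeOH, 23 °C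
Reagents that add atoms: none
Why: Diimide reduces the cis-disubstituted ring A alkene and leaves the trisubstituted side-chain alkene and the ketone.

**Step 20**
Reactants: 27 8-oxo-decalin
Product: 29 7α-triethylsilyloxy-8-ketone, via hydroxy ketone 28 (not isolated)
Conditions: LiN(i-Pr)2, THF, −78 °C; 2-(phenylsulfonyl)-3-phenyloxaziridine, −78 °C; Et3SiCl, imidazole, −78 → 23 °C
Reagents that add atoms: 2-(phenylsulfonyl)-3-phenyloxaziridine O=S(=O)(c1ccccc1)N1OC1c1ccccc1; chlorotriethylsilane CC[Si](Cl)(CC)CC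
Why: Kinetic enolisation occurs toward the C7 methylene (C9 is tertiary and next to quaternary C10), and axial attack of the oxaziridine on the α face, anti to the C10 methyl, gives the 7α (axial) oxygen; the alkoxide is silylated in the same flask.

**Step 21**
Reactants: 29 7α-triethylsilyloxy-8-ketone
Product: 30 7α-triethylsilyloxy-8(17)-ene
Conditions: Zn, CH2Br2, TiCl4, THF/CH2Cl2, 0 → 23 °C
Reagents that add atoms: dibromomethane BrCBr
Why: Lombardo methylenation is non-basic, so the hindered ketone is converted without epimerising C7 or C9.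

**Step 22**
Reactants: 30 7α-triethylsilyloxy-8(17)-ene
Product: 31 7α-hydroxy-8(17)-ene methyl ketone
Conditions: TsOH·H2O (cat.), acetone/H2O, 23 °C
Reagents that add atoms: water O
Why: Mild aqueous acid removes the dioxolane and the triethylsilyl ether in one operation.

**Step 23**
Reactants: 31 7α-hydroxy-8(17)-ene methyl ketone
Product: 32 ethyl ester of the target
Conditions: (EtO)2P(O)CH2CO2Et, NaH, THF, 0 → 65 °C
Reagents that add atoms: triethyl phosphonoacetate CCOC(=O)CP(=O)(OCC)OCC
Why: Horner–Wadsworth–Emmons olefination of the methyl ketone should favour the (E)-enoate (chain trans to the ester); any minor (Z)-isomer is removed by chromatography.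

**Step 24**
Reactants: 32 ethyl ester of the target
Product: 33 target acid
Conditions: LiOH, THF/MeOH/H2O, 23 °C; then aq. HCl
Reagents that add atoms: lithium hydroxide [Li+].[OH-]
Why: Saponification of the unhindered enoate leaves the allylic alcohol and all alkenes untouched.

**Compound list**
1 | geraniol | CC(C)=CCC/C(C)=C/CO | starting material
2 | (2S,3S)-2,3-epoxygeraniol | OC[C@@H]1O[C@@]1(C)CCC=C(C)C | intermediate
3 | (2S,3S)-2,3-epoxygeranyl tert-butyldimethylsilyl ether | CC(C)(C)[Si](C)(C)OC[C@@H]1O[C@@]1(C)CCC=C(C)C | intermediate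
4 | (S)-2-[(tert-butyldimethylsilyloxy)methyl]-2,6-dimethylhept-5-enal | O=C[C@@](C)(CCC=C(C)C)CO[Si](C)(C)C(C)(C)C | intermediate
5 | (3R,4S)-4-[(tert-butyldimethylsilyloxy)methyl]-4,8-dimethylnona-1,7-dien-3-ol | C=C[C@@H](O)[C@@](C)(CCC=C(C)C)CO[Si](C)(C)C(C)(C)C | intermediate
6 | 3-(tert-butyldiphenylsilyloxy)propanal | O=CCCO[Si](c1ccccc1)(c1ccccc1)C(C)(C)C | starting material
7 | methyl vinyl ketone | C=CC(C)=O | starting material
8 | (S)-2-[(tert-butyldiphenylsilyloxy)methyl]-5-oxohexanal | O=C[C@H](CO[Si](c1ccccc1)(c1ccccc1)C(C)(C)C)CCC(C)=O | intermediate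
9 | (R)-7,7-dibromo-5-[(tert-butyldiphenylsilyloxy)methyl]hept-6-en-2-one | BrC(Br)=C[C@H](CO[Si](c1ccccc1)(c1ccccc1)C(C)(C)C)CCC(C)=O | intermediate
10 | 1,3-dioxolane ketal of 9 (R) | BrC(Br)=C[C@H](CO[Si](c1ccccc1)(c1ccccc1)C(C)(C)C)CCC1(C)OCCO1 | intermediate
11 | lithium acetylide from 10 (R) | [Li]C#C[C@H](CO[Si](c1ccccc1)(c1ccccc1)C(C)(C)C)CCC1(C)OCCO1 | intermediate (not isolated)
12 | methyl (R)-4-[(tert-butyldiphenylsilyloxy)methyl]-6-(2-methyl-1,3-dioxolan-2-yl)hex-2-ynoate | COC(=O)C#C[C@H](CO[Si](c1ccccc1)(c1ccccc1)C(C)(C)C)CCC1(C)OCCO1 | intermediate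
13 | methyl (2Z,4R)-4-[(tert-butyldiphenylsilyloxy)methyl]-3-methyl-6-(2-methyl-1,3-dioxolan-2-yl)hex-2-enoate | COC(=O)/C=C(C)\[C@H](CO[Si](c1ccccc1)(c1ccccc1)C(C)(C)C)CCC1(C)OCCO1 | intermediate
14 | (2Z,4R)-4-[(tert-butyldiphenylsilyloxy)methyl]-3-methyl-6-(2-methyl-1,3-dioxolan-2-yl)hex-2-en-1-ol | OC/C=C(C)\[C@H](CO[Si](c1ccccc1)(c1ccccc1)C(C)(C)C)CCC1(C)OCCO1 | intermediate
15 | methanesulfonate of 14 (2Z,4R) | CS(=O)(=O)OC/C=C(C)\[C@H](CO[Si](c1ccccc1)(c1ccccc1)C(C)(C)C)CCC1(C)OCCO1 | intermediate (not isolated)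
16 | (2Z,4R)-allyl chloride of 14 | ClC/C=C(C)\[C@H](CO[Si](c1ccccc1)(c1ccccc1)C(C)(C)C)CCC1(C)OCCO1 | intermediate
17 | bis-allyl ether: (R)-carbinol carbon (C5) of 5 O-alkylated by the (Z)-allyl unit of 16; C3–OSi(t-Bu)Me2 | C=C[C@@H](OC/C=C(C)\[C@H](CO[Si](c1ccccc1)(c1ccccc1)C(C)(C)C)CCC1(C)OCCO1)[C@@](C)(CCC=C(C)C)CO[Si](C)(C)C(C)(C)C | intermediate
18 | bis-allyl ether with free C3–OH | C=C[C@@H](OC/C=C(C)\[C@H](CO[Si](c1ccccc1)(c1ccccc1)C(C)(C)C)CCC1(C)OCCO1)[C@@](C)(CCC=C(C)C)CO | intermediate
19 | C3 triflate of 18 | C=C[C@@H](OC/C=C(C)\[C@H](CO[Si](c1ccccc1)(c1ccccc1)C(C)(C)C)CCC1(C)OCCO1)[C@@](C)(CCC=C(C)C)COS(=O)(=O)C(F)(F)F | intermediate (not isolated)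
20 | C3 triphenylphosphonium triflate of the bis-allyl ether | C=C[C@@H](OC/C=C(C)\[C@H](CO[Si](c1ccccc1)(c1ccccc1)C(C)(C)C)CCC1(C)OCCO1)[C@@](C)(CCC=C(C)C)C[P+](c1ccccc1)(c1ccccc1)c1ccccc1.[O-]S(=O)(=O)C(F)(F)F | intermediate
21 | lithium alkoxide of the (R)-configured (5E,1Z)-1,5-dien-3-ol (temporary C2–C7 bond) carrying the C3 ylide | [Li]O[C@H](C/C=C/[C@@](C)(CCC=C(C)C)C=P(c1ccccc1)(c1ccccc1)c1ccccc1)/C=C(C)\[C@H](CO[Si](c1ccccc1)(c1ccccc1)C(C)(C)C)CCC1(C)OCCO1 | intermediate (not isolated)
22 | C2 aldehyde carrying the C3 ylide (C5–C10 bond formed, vinyl on C5) | C=C[C@@H]([C@@](C)(CCC=C(C)C)C=P(c1ccccc1)(c1ccccc1)c1ccccc1)[C@](C)(CC=O)[C@H](CO[Si](c1ccccc1)(c1ccccc1)C(C)(C)C)CCC1(C)OCCO1 | intermediate (not isolated)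
23 | ring A cyclohexene: C2=C3, C4 (methyl, homoprenyl), C5 (H, vinyl), C10 (methyl, CH(CH2OSi(t-Bu)Ph2)(CH2CH2-ketal) arm); configuration as in the target at C4, C5, C9, C10 | C=C[C@H]1[C@@](C)(CCC=C(C)C)C=CC[C@]1(C)[C@H](CO[Si](c2ccccc2)(c2ccccc2)C(C)(C)C)CCC2(C)OCCO2 | intermediate
24 | C8 primary alcohol of 23 | C=C[C@H]1[C@@](C)(CCC=C(C)C)C=CC[C@]1(C)[C@H](CO)CCC1(C)OCCO1 | intermediate
25 | C8 aldehyde | C=C[C@H]1[C@@](C)(CCC=C(C)C)C=CC[C@]1(C)[C@H](C=O)CCC1(C)OCCO1 | intermediate
26 | trans-fused 8-oxo-octalin (C2=C3), C9 side chain as ketal | O=C1CC[C@H]2[C@@](C)(CCC=C(C)C)C=CC[C@]2(C)[C@H]1CCC1(C)OCCO1 | intermediate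
27 | trans-fused 8-oxo-decalin, C9 side chain as ketal | O=C1CC[C@H]2[C@@](C)(CCC=C(C)C)CCC[C@]2(C)[C@H]1CCC1(C)OCCO1 | intermediate
28 | 7α-hydroxy-8-oxo-decalin | O=C1[C@H](O)C[C@H]2[C@@](C)(CCC=C(C)C)CCC[C@]2(C)[C@H]1CCC1(C)OCCO1 | intermediate (not isolated)
29 | 7α-triethylsilyloxy-8-oxo-decalin | O=C1[C@H](O[Si](CC)(CC)CC)C[C@H]2[C@@](C)(CCC=C(C)C)CCC[C@]2(C)[C@H]1CCC1(C)OCCO1 | intermediate
30 | 7α-triethylsilyloxy-8(17)-ene, side chain as ketal | C=C1[C@H](O[Si](CC)(CC)CC)C[C@H]2[C@@](C)(CCC=C(C)C)CCC[C@]2(C)[C@H]1CCC1(C)OCCO1 | intermediate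
31 | 7α-hydroxy-8(17)-ene with 3-oxobutyl side chain on C9 | C=C1[C@H](O)C[C@H]2[C@@](C)(CCC=C(C)C)CCC[C@]2(C)[C@H]1CCC(C)=O | intermediate
32 | ethyl (E)-ester of the target | C=C1[C@H](O)C[C@H]2[C@@](C)(CCC=C(C)C)CCC[C@]2(C)[C@H]1CC/C(C)=C/C(=O)OCC | intermediate
33 | target acid (4R,5S,7R,9R,10S) | C=C1[C@H](O)C[C@H]2[C@@](C)(CCC=C(C)C)CCC[C@]2(C)[C@H]1CC/C(C)=C/C(=O)O | target

**Totals:** 24 steps; longest linear sequence 20 steps (steps 5–11, then 12–24).

**Steps most likely to fail**

Step 15. The one-flask sequence may break down through metalation at the wrong allylic position or a [1,2]-shift, through incomplete Li/K exchange before the oxy-Cope step, or through a failed proton hand-over between enolate and phosphonium. The fallback runs the same bond reorganisation stepwise with isolated intermediates and a different ring A closure. From 17, n-BuLi in THF at −78 °C would give the [2,3]-Wittig dienol F1, and KH/18-crown-6 would rearrange it to the oxy-Cope aldehyde F2. HF·pyridine would then free the hydroxy aldehyde F3 and Dess–Martin oxidation would give the dialdehyde F4. McMurry coupling (low-valent titanium from TiCl3 and Zn–Cu, DME, reflux) would form C2=C3 and return to 23.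

Step 18. The acyl radical may close 5-exo, add to the ring A alkene, or lose CO before cyclising. The fallback is a polar ring B closure. From 23, hydroboration with 9-BBN and NaOH/H2O2 oxidation would give the C7 primary alcohol F5, and I2/PPh3/imidazole the iodide F6. Bu4NF would then give the alcohol F7 and Dess–Martin oxidation the iodo aldehyde F8. SmI2 (THF/HMPA) Barbier cyclisation would form C7–C8 as the ring B alcohol F9, and a second Dess–Martin oxidation returns to 26.

Step 4. Vinyl transfer to the hindered α-quaternary aldehyde may be slow or show poor facial selectivity. From 4, CH2=CHMgBr would give the carbinol mixture F10 and Dess–Martin oxidation the vinyl ketone F11. Reduction with (S)-2-methyl-CBS-oxazaborolidine and BH3·SMe2 would then set the (R)-carbinol and return to 5.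

**Further compounds**
F1 | step 15 | (R)-configured (5E,1Z)-1,5-dien-3-ol with C3–OSi(t-Bu)Me2 | O[C@H](C/C=C/[C@@](C)(CCC=C(C)C)CO[Si](C)(C)C(C)(C)C)/C=C(C)\[C@H](CO[Si](c1ccccc1)(c1ccccc1)C(C)(C)C)CCC1(C)OCCO1
F2 | step 15 | oxy-Cope C2 aldehyde with C3–OSi(t-Bu)Me2 | C=C[C@@H]([C@@](C)(CCC=C(C)C)CO[Si](C)(C)C(C)(C)C)[C@](C)(CC=O)[C@H](CO[Si](c1ccccc1)(c1ccccc1)C(C)(C)C)CCC1(C)OCCO1
F3 | step 15 | C3 hydroxy C2 aldehyde | C=C[C@@H]([C@@](C)(CCC=C(C)C)CO)[C@](C)(CC=O)[C@H](CO[Si](c1ccccc1)(c1ccccc1)C(C)(C)C)CCC1(C)OCCO1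
F4 | step 15 | C2,C3 dialdehyde | C=C[C@@H]([C@@](C)(CCC=C(C)C)C=O)[C@](C)(CC=O)[C@H](CO[Si](c1ccccc1)(c1ccccc1)C(C)(C)C)CCC1(C)OCCO1
F5 | step 18 | C7 primary alcohol from hydroboration of 23 | OCC[C@H]1[C@@](C)(CCC=C(C)C)C=CC[C@]1(C)[C@H](CO[Si](c2ccccc2)(c2ccccc2)C(C)(C)C)CCC2(C)OCCO2
F6 | step 18 | C7 iodide | ICC[C@H]1[C@@](C)(CCC=C(C)C)C=CC[C@]1(C)[C@H](CO[Si](c2ccccc2)(c2ccccc2)C(C)(C)C)CCC2(C)OCCO2
F7 | step 18 | C7 iodide with free C8–OH | ICC[C@H]1[C@@](C)(CCC=C(C)C)C=CC[C@]1(C)[C@H](CO)CCC1(C)OCCO1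
F8 | step 18 | C7 iodide C8 aldehyde | ICC[C@H]1[C@@](C)(CCC=C(C)C)C=CC[C@]1(C)[C@H](C=O)CCC1(C)OCCO1
F9 | step 18 | ring B 8-hydroxy-octalin (C8 epimers) | OC1CC[C@H]2[C@@](C)(CCC=C(C)C)C=CC[C@]2(C)[C@H]1CCC1(C)OCCO1
F10 | step 4 | vinyl carbinol, mixture at the carbinol carbon | C=CC(O)[C@@](C)(CCC=C(C)C)CO[Si](C)(C)C(C)(C)C
F11 | step 4 | (S)-vinyl ketone | C=CC(=O)[C@@](C)(CCC=C(C)C)CO[Si](C)(C)C(C)(C)C
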